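**Retrosynthetic overview**
1. The ferulate on the propyl chain goes on last, by a Mitsunobu esterification that tolerates free phenols. All silyl groups are removed one step earlier.
2. Key disconnection: the benzene ring of the benzofuran (ring A) and the dihydrofuran ring (ring B) are made together. A 3-alkoxy-2-pyrone cycloadds to a pendant vinyl group, then CO2 is lost and the ring is dehydrogenated.
3. The pyrone already carries the future 7-OMe group and the C5 chain. It is joined to the benzylic carbinol by carbenoid O–H insertion of a diazo compound made from triacetic acid lactone.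
4. One iridium-catalysed anti-(hydroxymethyl)allylation of silylated vanillin sets both stereocentres. Its vinyl group becomes C3a/C4 of ring A, and its primary OH takes the p-coumarate.
5. Ring order: the three outer arenes and the sacrificial pyrone are bought. Rings A and B form simultaneously in step 9.

Assumption: (R)-SEGPHOS delivers the (1R) carbinol, as in related aryl aldehyde allylations. If the sense is opposite, the antipodal ligand is used.

**Step 1**
Reactants: 1 vanillin
Product: 2 3-methoxy-4-(triisopropylsilyloxy)benzaldehyde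
Conditions: TIPSCl (1.1 equiv), imidazole (1.2 equiv), DMF, 23 °C
Reagents that add atoms: triisopropylsilyl chloride CC(C)[Si](Cl)(C(C)C)C(C)C
Why: Imidazole-promoted silyl ether protection of the phenol, with the bulky TIPS group chosen because it must survive carbonate base and 2-propanol at 90 °C in step 2.

**Step 2**
Reactants: 2 3-methoxy-4-(triisopropylsilyloxy)benzaldehyde; 3 4-vinyl-1,3-dioxolan-2-one
Product: 4 (1R,2S)-2-ethenyl-1-[3-methoxy-4-(triisopropylsilyloxy)phenyl]propane-1,3-diol
Conditions: [Ir(cod)Cl]2 (2.5 mol %), (R)-SEGPHOS (5 mol %), 4-cyano-3-nitrobenzoic acid (10 mol %), Cs2CO3 (20 mol %), 2-propanol (2 equiv), THF, 90 °C, sealed tube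
Reagents that add atoms: none
Why: Krische-type transfer-hydrogenative carbonyl (hydroxymethyl)allylation, in which the branched allylic carbonate ionises and loses CO2 to an (E)-σ-(hydroxymethyl)allyl iridium species that adds to the aldehyde through a closed chair transition state (anti relationship) while the ligand selects the aldehyde face, so both stereocentres (1R,2S) are set here.

**Step 3**
Reactants: 5 (E)-4-hydroxycinnamic acid
Product: 7 (E)-3-[4-(tert-butyldimethylsilyloxy)phenyl]prop-2-enoic acid, via bis-silylated coumarate 6 (not isolated)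
Conditions: TBSCl (2.3 equiv), imidazole (2.5 equiv), DMF, 23 °C; then AcOH–THF–H2O, 23 °C
Reagents that add atoms: tert-butyldimethylsilyl chloride CC(C)(C)[Si](C)(C)Cl
Why: Exhaustive silylation followed by selective hydrolysis of the much more labile silyl ester gives phenol protection as a silyl ether and leaves the acid free.

**Step 4**
Reactants: 4 anti diol; 7 TBS-protected p-coumaric acid
Product: 8 (2S,3R)-2-ethenyl-3-hydroxy-3-[3-methoxy-4-(triisopropylsilyloxy)phenyl]propyl (E)-3-[4-(tert-butyldimethylsilyloxy)phenyl]prop-2-enoate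
Conditions: 7 (1.0 equiv), DCC (1.05 equiv), DMAP (5 mol %), CH2Cl2, −10 to 0 °C
Reagents that add atoms: none
Why: Steglich esterification, in which the primary hydroxyl is acylated much faster than the hindered secondary benzylic one and no stereocentre is touched.

**Step 5**
Reactants: 9 4-hydroxy-6-methyl-2H-pyran-2-one; 10 tert-butyl(2-iodoethoxy)dimethylsilane
Product: 11 6-[3-(tert-butyldimethylsilyloxy)propyl]-4-hydroxy-2H-pyran-2-one
Conditions: LDA (2.3 equiv), THF–DMPU, −78 °C; 10, −78 to −20 °C; cold 1 M HCl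
Reagents that add atoms: none
Why: Dianion alkylation, in which the second deprotonation occurs at the C6 methyl group and that carbanion is the most nucleophilic site, so the iodide extends it to the three-carbon chain.

**Step 6**
Reactants: 11 6-[3-(tert-butyldimethylsilyloxy)propyl]-4-hydroxy-2H-pyran-2-one
Product: 12 6-[3-(tert-butyldimethylsilyloxy)propyl]-3-diazo-2H-pyran-2,4(3H)-dione
Conditions: 4-acetamidobenzenesulfonyl azide (1.1 equiv), Et3N, MeCN, 0 to 23 °C
Reagents that add atoms: 4-acetamidobenzenesulfonyl azide CC(=O)Nc1ccc(cc1)S(=O)(=O)N=[N+]=[N-]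
Why: Regitz diazo transfer onto C3, the active methylene position of the pyran-2,4-dione tautomer.

**Step 7**
Reactants: 8 secondary carbinol; 12 diazopyrandione
Product: 13 (2S,3R)-2-ethenyl-3-({4-hydroxy-2-oxo-6-[3-(tert-butyldimethylsilyloxy)propyl]-2H-pyran-3-yl}oxy)-3-[3-methoxy-4-(triisopropylsilyloxy)phenyl]propyl (E)-3-[4-(tert-butyldimethylsilyloxy)phenyl]prop-2-enoate
Conditions: Rh2(OAc)4 (2 mol %), 12 (1.5 equiv, slow addition), 4 Å sieves, 1,2-dichloroethane, 70 °C
Reagents that add atoms: none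
Why: Rhodium-carbenoid O–H insertion of a cyclic 2-diazo-1,3-dicarbonyl compound, which proceeds through an oxonium ylide and proton transfer at oxygen only, so the carbinol C–O bond and its configuration are retained and the product enolises to the 4-hydroxypyrone.

**Step 8**
Reactants: 13 4-hydroxypyrone ether
Product: 14 (2S,3R)-2-ethenyl-3-({4-methoxy-2-oxo-6-[3-(tert-butyldimethylsilyloxy)propyl]-2H-pyran-3-yl}oxy)-3-[3-methoxy-4-(triisopropylsilyloxy)phenyl]propyl (E)-3-[4-(tert-butyldimethylsilyloxy)phenyl]prop-2-enoate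
Conditions: Me2SO4 (1.2 equiv), K2CO3 (1.5 equiv), dry acetone, 50 °C
Reagents that add atoms: dimethyl sulfate COS(=O)(=O)OC
Why: Williamson-type O-alkylation of the only acidic site, the vinylogous acid (pKa about 5), where the hard electrophile gives the 4-methoxy-2-pyrone that becomes the 7-OMe group.

**Step 9**
Reactants: 14 4-methoxypyrone ether
Product: 17 [(2R,3S)-5-[3-(tert-butyldimethylsilyloxy)propyl]-7-methoxy-2-[3-methoxy-4-(triisopropylsilyloxy)phenyl]-2,3-dihydro-1-benzofuran-3-yl]methyl (E)-3-[4-(tert-butyldimethylsilyloxy)phenyl]prop-2-enoate, via bridged lactone cycloadduct 15 (not isolated), via 3a,4-dihydrobenzofuran diene 16 (not isolated)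
Conditions: 1,2-dichlorobenzene (0.01 M), BHT (0.1 equiv), 180 °C, sealed tube, 36 h; cool to 0 °C, DDQ (1.05 equiv), 30 min
Reagents that add atoms: none
Why: Proposed new method: the pyrone is held three atoms from the vinyl group exactly as in furan and aminopyrone intramolecular Diels–Alder reactions, so a [4+2] cycloaddition across pyrone C3/C6 closes the six-membered carbocycle and the five-membered oxacycle in one event, the bridged lactone 15 then loses CO2 irreversibly (retro-Diels–Alder) to diene 16 and DDQ removes the last two ring hydrogens, which erases the transient sp3 centres while C2 and C3 lie outside the reacting π system and keep the step 2 configuration (anti diol with retention gives the trans ring); the closest known reaction type is the intramolecular 2-pyrone Diels–Alder/decarboxylation route to indolines and hydroindolines.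

**Step 10**
Reactants: 17 tris-silylated dihydrobenzofuran
Product: 18 [(2R,3S)-2-(4-hydroxy-3-methoxyphenyl)-5-(3-hydroxypropyl)-7-methoxy-2,3-dihydro-1-benzofuran-3-yl]methyl (E)-3-(4-hydroxyphenyl)prop-2-enoate
Conditions: TBAF (4 equiv), AcOH (4 equiv), THF, 0 to 23 °C
Reagents that add atoms: none
Why: Fluoride-mediated desilylation of all three silyl ethers, buffered with acetic acid so that no free phenoxide attacks the cinnamate ester or opens the benzylic ether.

**Step 11**
Reactants: 18 phenolic primary alcohol; 19 (E)-ferulic acid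
Product: 20 (+)-boehmenan X
Conditions: 19 (1.2 equiv), PPh3 (1.3 equiv), DIAD (1.3 equiv), THF, 0 to 23 °C
Reagents that add atoms: none
Why: Mitsunobu esterification, in which only the single aliphatic hydroxyl is activated and the carboxylic acid (pKa about 4.5) outcompetes the three phenols (pKa about 10) as pronucleophile, at a primary carbon so no stereocentre is involved.

**Compound list**
1 | vanillin (4-hydroxy-3-methoxybenzaldehyde) | COc1cc(C=O)ccc1O | starting material
2 | 3-methoxy-4-(triisopropylsilyloxy)benzaldehyde | COc1cc(C=O)ccc1O[Si](C(C)C)(C(C)C)C(C)C | intermediate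
3 | 4-vinyl-1,3-dioxolan-2-one (racemic vinyl ethylene carbonate) | C=CC1COC(=O)O1 | starting material
4 | (1R,2S)-2-ethenyl-1-[3-methoxy-4-(triisopropylsilyloxy)phenyl]propane-1,3-diol (anti) | C=C[C@@H](CO)[C@H](c1ccc(O[Si](C(C)C)(C(C)C)C(C)C)c(OC)c1)O | intermediate
5 | (E)-4-hydroxycinnamic acid (p-coumaric acid) | OC(=O)/C=C/c1ccc(O)cc1 | starting material
6 | tert-butyldimethylsilyl (E)-3-[4-(tert-butyldimethylsilyloxy)phenyl]prop-2-enoate | CC(C)(C)[Si](C)(C)OC(=O)/C=C/c1ccc(O[Si](C)(C)C(C)(C)C)cc1 | intermediate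
7 | (E)-3-[4-(tert-butyldimethylsilyloxy)phenyl]prop-2-enoic acid | OC(=O)/C=C/c1ccc(O[Si](C)(C)C(C)(C)C)cc1 | intermediate
8 | (2S,3R)-2-ethenyl-3-hydroxy-3-[3-methoxy-4-(triisopropylsilyloxy)phenyl]propyl (E)-3-[4-(tert-butyldimethylsilyloxy)phenyl]prop-2-enoate | C=C[C@@H](COC(=O)/C=C/c1ccc(O[Si](C)(C)C(C)(C)C)cc1)[C@H](c1ccc(O[Si](C(C)C)(C(C)C)C(C)C)c(OC)c1)O | intermediate
9 | 4-hydroxy-6-methyl-2H-pyran-2-one (triacetic acid lactone) | CC1=CC(O)=CC(=O)O1 | starting material
10 | tert-butyl(2-iodoethoxy)dimethylsilane | CC(C)(C)[Si](C)(C)OCCI | starting material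
11 | 6-[3-(tert-butyldimethylsilyloxy)propyl]-4-hydroxy-2H-pyran-2-one | CC(C)(C)[Si](C)(C)OCCCC1=CC(O)=CC(=O)O1 | intermediate
12 | 6-[3-(tert-butyldimethylsilyloxy)propyl]-3-diazo-2H-pyran-2,4(3H)-dione | CC(C)(C)[Si](C)(C)OCCCC1=CC(=O)C(=[N+]=[N-])C(=O)O1 | intermediate
13 | 4-hydroxy-2-pyron-3-yl ether of 8 (carbinol carbon R, adjacent carbon S) | C=C[C@@H](COC(=O)/C=C/c1ccc(O[Si](C)(C)C(C)(C)C)cc1)[C@H](c1ccc(O[Si](C(C)C)(C(C)C)C(C)C)c(OC)c1)OC1=C(O)C=C(CCCO[Si](C)(C)C(C)(C)C)OC1=O | intermediate
14 | 4-methoxy-2-pyron-3-yl ether of 8 (carbinol carbon R, adjacent carbon S) | C=C[C@@H](COC(=O)/C=C/c1ccc(O[Si](C)(C)C(C)(C)C)cc1)[C@H](c1ccc(O[Si](C(C)C)(C(C)C)C(C)C)c(OC)c1)OC1=C(OC)C=C(CCCO[Si](C)(C)C(C)(C)C)OC1=O | intermediate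
15 | 2-oxabicyclo[2.2.2]oct-5-en-3-one cycloadduct fused to the new tetrahydrofuran ring (C2 R, C3 S; the three new centres are transient and not specified) | C1C2[C@@H](COC(=O)/C=C/c3ccc(O[Si](C)(C)C(C)(C)C)cc3)[C@H](c3ccc(O[Si](C(C)C)(C(C)C)C(C)C)c(OC)c3)OC24C(OC)=CC1(CCCO[Si](C)(C)C(C)(C)C)OC4=O | intermediate
16 | 3a,4-dihydro form of 17 with C5=C6 and C7=C7a double bonds (C2 R, C3 S; C3a transient) | C1C2[C@@H](COC(=O)/C=C/c3ccc(O[Si](C)(C)C(C)(C)C)cc3)[C@H](c3ccc(O[Si](C(C)C)(C(C)C)C(C)C)c(OC)c3)OC2=C(OC)C=C1CCCO[Si](C)(C)C(C)(C)C | intermediate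
17 | [(2R,3S)-5-[3-(tert-butyldimethylsilyloxy)propyl]-7-methoxy-2-[3-methoxy-4-(triisopropylsilyloxy)phenyl]-2,3-dihydro-1-benzofuran-3-yl]methyl (E)-3-[4-(tert-butyldimethylsilyloxy)phenyl]prop-2-enoate | CC(C)(C)[Si](C)(C)OCCCc1cc(OC)c2c(c1)[C@@H](COC(=O)/C=C/c1ccc(O[Si](C)(C)C(C)(C)C)cc1)[C@H](c1ccc(O[Si](C(C)C)(C(C)C)C(C)C)c(OC)c1)O2 | intermediate
18 | [(2R,3S)-2-(4-hydroxy-3-methoxyphenyl)-5-(3-hydroxypropyl)-7-methoxy-2,3-dihydro-1-benzofuran-3-yl]methyl (E)-3-(4-hydroxyphenyl)prop-2-enoate | OCCCc1cc(OC)c2c(c1)[C@@H](COC(=O)/C=C/c1ccc(O)cc1)[C@H](c1ccc(O)c(OC)c1)O2 | intermediate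
19 | (E)-ferulic acid | COc1cc(/C=C/C(O)=O)ccc1O | starting material
20 | (+)-boehmenan X (2R,3S) | COc1cc(/C=C/C(=O)OCCCc2cc(OC)c3c(c2)[C@@H](COC(=O)/C=C/c2ccc(O)cc2)[C@H](c2ccc(O)c(OC)c2)O3)ccc1O | target

**Totals**
- Total step count: 11.
- Longest linear sequence: 8 steps (1, 2, 4, 7, 8, 9, 10, 11).

**Three steps most likely to fail**

**Step 9 (cycloaddition).**
- Risk: the unactivated vinyl group may not engage the donor-substituted pyrone below the temperature at which the benzylic C–O bond ionises.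
- Change: the dienophile is changed rather than the heating, and the fallback sets out from 14.
- Cross-metathesis with phenyl vinyl sulfone (second-generation Hoveyda–Grubbs catalyst, CH2Cl2, 40 °C) gives the (E)-vinyl sulfone F1.
- This electron-poor alkyne equivalent matches the electron-rich 3,4-dialkoxypyrone in a normal-demand intramolecular cycloaddition at about 110 °C (toluene, NaHCO3). The product is the sulfonyl bridged lactone F2.
- F2 decarboxylates to the sulfonyl diene F3, and loss of the sulfinate then aromatises the ring without any oxidant.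
- The route is rejoined at 17.

**Step 7 (O–H insertion).**
- Risk: the carbenoid may prefer the alkenes or the electron-rich arene over the hindered carbinol.
- Change: the C–O bond is made by cross-coupling instead, and the fallback sets out from 11 and 8.
- Compound 11 is O-methylated (Me2SO4, K2CO3, acetone) to 4-methoxy-6-[3-(tert-butyldimethylsilyloxy)propyl]-2H-pyran-2-one F4.
- F4 is brominated at C3 (NBS, MeCN) to the 3-bromopyrone F5.
- F5 is coupled with carbinol 8 (CuI, 3,4,7,8-tetramethyl-1,10-phenanthroline, Cs2CO3, toluene, 90 °C), which retains the carbinol configuration.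
- The route is rejoined at 14, and 12 and 13 are skipped.

**Step 2 (allylation).**
- Risk: the cyclic carbonate may perform poorly as allyl donor with this aldehyde.
- Change: auxiliary control replaces catalysis, and the fallback sets out from 2.
- The boron dienolate of commercial (R)-4-benzyl-3-[(E)-but-2-enoyl]-1,3-oxazolidin-2-one (Bu2BOTf, Et3N, CH2Cl2, −78 °C) undergoes a deconjugative Evans syn aldol reaction at its α-carbon. The product is the α-vinyl syn-aldol imide F6.
- LiBH4 (Et2O, MeOH, 0 °C) reduces the imide carbonyl to the primary alcohol.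
- The route is rejoined at 4 with the same (1R,2S) configuration.

**Further compounds**
F1 | step 9 | (E)-2-(phenylsulfonyl)ethenyl analogue of 14 (carbinol carbon and adjacent carbon arranged in space as in 14) | O=S(=O)(c1ccccc1)/C=C/[C@@H](COC(=O)/C=C/c1ccc(O[Si](C)(C)C(C)(C)C)cc1)[C@H](c1ccc(O[Si](C(C)C)(C(C)C)C(C)C)c(OC)c1)OC1=C(OC)C=C(CCCO[Si](C)(C)C(C)(C)C)OC1=O
F2 | step 9 | 4-(phenylsulfonyl) analogue of bridged lactone 15 | O=S(=O)(c1ccccc1)C1C2[C@@H](COC(=O)/C=C/c3ccc(O[Si](C)(C)C(C)(C)C)cc3)[C@H](c3ccc(O[Si](C(C)C)(C(C)C)C(C)C)c(OC)c3)OC24C(OC)=CC1(CCCO[Si](C)(C)C(C)(C)C)OC4=O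
F3 | step 9 | 4-(phenylsulfonyl) analogue of diene 16 | O=S(=O)(c1ccccc1)C1C2[C@@H](COC(=O)/C=C/c3ccc(O[Si](C)(C)C(C)(C)C)cc3)[C@H](c3ccc(O[Si](C(C)C)(C(C)C)C(C)C)c(OC)c3)OC2=C(OC)C=C1CCCO[Si](C)(C)C(C)(C)C
F4 | step 7 | 4-methoxy-6-[3-(tert-butyldimethylsilyloxy)propyl]-2H-pyran-2-one | CC(C)(C)[Si](C)(C)OCCCC1=CC(OC)=CC(=O)O1
F5 | step 7 | 3-bromo-4-methoxy-6-[3-(tert-butyldimethylsilyloxy)propyl]-2H-pyran-2-one | CC(C)(C)[Si](C)(C)OCCCC1=CC(OC)=C(Br)C(=O)O1
F6 | step 2 | (R)-4-benzyl-3-{(2R,3R)-2-ethenyl-3-hydroxy-3-[3-methoxy-4-(triisopropylsilyloxy)phenyl]propanoyl}-1,3-oxazolidin-2-one | C=C[C@@H](C(=O)N1C(=O)OC[C@H]1Cc1ccccc1)[C@H](c1ccc(O[Si](C(C)C)(C(C)C)C(C)C)c(OC)c1)O
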